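**Strategy.** The bornane core is treated as a hidden Diels–Alder adduct. Cutting C3–C4 (the ring CH2 next to the ether carbon, to the unsubstituted bridgehead CH) together with C1–C2 reveals a 1,5,5-trimethylcyclopentadiene (C1=C6–C5=C4, gem-dimethyl C7) and an aryl vinyl ether (C2=C3). The two are already joined through the benzylic CH2 on the inner diene carbon C6. A type 2 intramolecular Diels–Alder reaction of this achiral precursor therefore closes the norbornene and the seven-membered benzoxepine ring in one operation and creates C1 (quaternary), C2 and C4. Forced exo-face hydrogenation sets C6; acylation, formylation and a Schiff-base resolution complete the target.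

Key step: step 5

Remark: locants C1–C7 are those of bornane (C1 methyl-bearing bridgehead, C2 O-bearing carbon, C3 ring CH2, C4 bridgehead CH, C5 CH2, C6 carbon bearing the benzylic CH2, C7 CMe2). The key step starts from an achiral diene, so the intermediates after it are racemic until the resolution; they are written as the enantiomer that is carried on to the target.

Step 1
Reactants: 1 2,4,6-trihydroxybenzaldehyde
Product: 2 2-hydroxy-4,6-bis(methoxymethoxy)benzaldehyde
Conditions: MOMCl (2.1 equiv), i-Pr2NEt, CH2Cl2, 0 °C to rt
Reagents that add atoms: chloromethyl methyl ether, COCCl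
Why: O-alkylation (MOM protection) should stop at the bis-ether because the last ortho OH is hydrogen-bonded to the aldehyde and least nucleophilic, which leaves free exactly the oxygen that becomes the ring ether.

Step 2
Reactants: 2 2-hydroxy-4,6-bis(methoxymethoxy)benzaldehyde
Product: 3 2-(ethenyloxy)-4,6-bis(methoxymethoxy)benzaldehyde
Conditions: vinyl acetate (3 equiv), [IrCl(cod)]2 (1 mol%), Na2CO3 (0.6 equiv), PhMe, 100 °C
Reagents that add atoms: vinyl acetate, CC(=O)OC=C
Why: Iridium-catalysed transfer vinylation of a phenol (addition of the phenoxide to coordinated vinyl acetate, then loss of acetate) installs the dienophile as an aryl vinyl ether that tolerates the basic and organometallic steps that follow.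

Step 3
Reactants: 3 2-(ethenyloxy)-4,6-bis(methoxymethoxy)benzaldehyde; 4 2,2-dimethylcyclopentan-1-one
Product: 5 (2E)-2-{[2-(ethenyloxy)-4,6-bis(methoxymethoxy)phenyl]methylidene}-5,5-dimethylcyclopentan-1-one
Conditions: KOH, EtOH, 60 °C
Reagents that add atoms: none
Why: Claisen–Schmidt (crossed aldol) condensation is unambiguous because ketone 4 has a single enolisable position and aldehyde 3 has none, and the E enone is the thermodynamic product.

Step 4
Reactants: 5 (2E)-2-{[2-(ethenyloxy)-4,6-bis(methoxymethoxy)phenyl]methylidene}-5,5-dimethylcyclopentan-1-one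
Product: 8 2-{[2-(ethenyloxy)-4,6-bis(methoxymethoxy)phenyl]methyl}-1,5,5-trimethylcyclopenta-1,3-diene, via exocyclic diene 6 (not isolated), via exo-methylene cyclopentene 7 (not isolated)
Conditions: Ph3PCH3Br (1.5 equiv), KOt-Bu (3 equiv), THF–DMSO, 0 °C to rt; then 60 °C
Reagents that add atoms: methyltriphenylphosphonium bromide, C[P+](c1ccccc1)(c1ccccc1)c1ccccc1.[Br-]
Why: Wittig methylenation of the non-enolisable ketone gives 6, and the excess KOt-Bu in DMSO should then move both double bonds into the ring by two 1,3-prototropic shifts through allyl/benzyl and pentadienyl anions (base-mediated alkene isomerisation), 8 being the expected thermodynamic sink because it alone has both C=C bonds endocyclic and one of them tetrasubstituted, while the twisted 2,6-dioxygenated aryl gives the benzylidene isomers little conjugative gain.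

Step 5
Reactants: 8 2-{[2-(ethenyloxy)-4,6-bis(methoxymethoxy)phenyl]methyl}-1,5,5-trimethylcyclopenta-1,3-diene
Product: 9 rac-(1S,2S,4S)-norbornene-fused benzoxepine (Diels–Alder adduct; aryl O endo on C2, benzylic CH2 on alkene carbon C6)
Conditions: degassed PhMe (0.01 M), BHT (0.1 equiv), K2CO3 (solid, acid scavenger), sealed tube, 190 °C
Reagents that add atoms: none
Why: Thermal, concerted [4+2] cycloaddition of the type 2 intramolecular Diels–Alder class (closest precedents: bridgehead-alkene-forming cyclisations of 2-tethered dienes and the thermal additions of vinyl ethers and vinyl acetate to cyclopentadienes), in which C2 of the vinyl ether bonds to C1 and C3 to C4. The six-membered carbocycle C1–C6 of the norbornene closes by cycloaddition, and the seven-membered oxepine closes in the bridged mode through the four-atom O–aryl–CH2 tether. C1 (quaternary), C2 and C4 are created together: suprafacial addition fixes their relative configuration and the tether forces the aryloxy group endo, whereas the two faces of achiral 8 are enantiotopic, so 9 forms as a racemate that is resolved in step 8. Regioselectivity is secured by the tether, since the reverse orientation would require C5=C6 to be a trans alkene in an eight-membered ring, and periselectivity by the quaternary C7, which blocks [1,5]-hydrogen shifts of the diene. The price is a pyramidalised C5=C6 bond bent towards the endo face, the direction in which norbornene alkenes are already bent; high dilution and a radical inhibitor should suppress oligomerisation.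

Step 6
Reactants: 9 rac-(1S,2S,4S)-norbornene-fused benzoxepine
Product: 10 rac-(1R,2S,4R,6S)-bornane-fused benzoxepine bis-MOM ether
Conditions: H2 (3 atm), Pd/C (10%), EtOAc, rt
Reagents that add atoms: none
Why: Heterogeneous syn-hydrogenation of the strained alkene sets C6, because both hydrogens must arrive on the exo (C7) face: the benzylic CH2 is locked endo by the oxepine ring (an exo CH2 on C6 cannot reach the endo oxygen on C2) and the pyramidalised alkene bulges towards that face.

Step 7
Reactants: 10 rac-(1R,2S,4R,6S)-bornane-fused benzoxepine bis-MOM ether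
Product: 12 rac-dihydroxy aryl ketone (3-methylbutanoyl between the two OH groups), via bis-MOM ketone 11 (not isolated)
Conditions: n-BuLi (1.3 equiv), TMEDA, THF, 0 °C; (i-BuCO)2O, −78 °C to rt; then 3 M HCl, MeOH, 50 °C
Reagents that add atoms: 3-methylbutanoic anhydride, CC(C)CC(=O)OC(=O)CC(C)C
Why: Directed ortho-metalation should select the ring C–H flanked by the two chelating OMOM groups over the one next to the hindered bornyl ether, the aryllithium is acylated by the anhydride (the doubly ortho-substituted ketone resists a second addition), and acid then cleaves both MOM acetals without touching the secondary alkyl aryl ether or any stereocenter.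

Step 8
Reactants: 12 rac-dihydroxy aryl ketone
Product: 14 (S)-1-phenylethyl Schiff base of the target with the (1R,2S,4R,6S) core, via aryl iminium chloride 13 (not isolated)
Conditions: [Me2N=CHCl]Cl (1.5 equiv), MeCN, 0 °C to rt; then (S)-1-phenylethylamine (5 equiv), EtOH, rt; fractional crystallisation (or chromatography on Et3N-deactivated SiO2)
Reagents that add atoms: (chloromethylene)dimethyliminium chloride, C[N+](C)=CCl.[Cl-]; (S)-1-phenylethan-1-amine, C[C@H](N)c1ccccc1
Why: Vilsmeier–Haack formylation attacks the only unsubstituted ring carbon (ortho to OH and to the ether O), and the aryl iminium salt 13 is intercepted by the primary amine (transimination) to give hydrogen-bonded Schiff bases that are diastereomers because the amine is (S), so their separation is a classical resolution that fixes the absolute configuration (to be assigned by X-ray analysis against the known amine centre).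

Step 9
Reactants: 14 (S)-1-phenylethyl Schiff base
Product: 15 target, (1R,2S,4R,6S)
Conditions: 1 M HCl, THF, 40 °C
Reagents that add atoms: water, O
Why: Acid hydrolysis of the imine releases the aldehyde and the resolving amine under conditions that leave the bornyl aryl ether, the ketone and all four stereocenters untouched.

**Compound list**

1 | 2,4,6-trihydroxybenzaldehyde | O=Cc1c(O)cc(O)cc1O | starting material
2 | 2-hydroxy-4,6-bis(methoxymethoxy)benzaldehyde | O=Cc1c(O)cc(OCOC)cc1OCOC | intermediate
3 | 2-(ethenyloxy)-4,6-bis(methoxymethoxy)benzaldehyde | O=Cc1c(OC=C)cc(OCOC)cc1OCOC | intermediate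
4 | 2,2-dimethylcyclopentan-1-one | CC1(C)CCCC1=O | starting material
5 | (2E)-2-{[2-(ethenyloxy)-4,6-bis(methoxymethoxy)phenyl]methylidene}-5,5-dimethylcyclopentan-1-one | CC1(C)CC/C(=C\c2c(OC=C)cc(OCOC)cc2OCOC)C1=O | intermediate
6 | (1E)-1-{[2-(ethenyloxy)-4,6-bis(methoxymethoxy)phenyl]methylidene}-3,3-dimethyl-2-methylidenecyclopentane (not isolated) | CC1(C)CC/C(=C\c2c(OC=C)cc(OCOC)cc2OCOC)C1=C | intermediate
7 | 1-{[2-(ethenyloxy)-4,6-bis(methoxymethoxy)phenyl]methyl}-4,4-dimethyl-5-methylidenecyclopent-1-ene (not isolated) | C=C1C(Cc2c(OC=C)cc(OCOC)cc2OCOC)=CCC1(C)C | intermediate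
8 | 2-{[2-(ethenyloxy)-4,6-bis(methoxymethoxy)phenyl]methyl}-1,5,5-trimethylcyclopenta-1,3-diene | CC1=C(Cc2c(OC=C)cc(OCOC)cc2OCOC)C=CC1(C)C | intermediate
9 | rac-(1S,2S,4S)-1,7,7-trimethylbicyclo[2.2.1]hept-5-ene whose endo O on C2 and CH2 on C6 are the ortho O and CH2 of one benzene ring (oxepine ring O–C2–C1–C6–CH2–ArC–ArC); OCH2OCH3 ortho and para to the CH2-bearing ring carbon | c1c(OCOC)cc2c(c1OCOC)CC1=C[C@@H]3C[C@H](O2)[C@@]1(C)C3(C)C | intermediate
10 | rac-(1R,2S,4R,6S)-5,6-dihydro derivative of 9 (bornane with endo aryl-O on C2 and endo aryl-CH2 on C6) | c1c(OCOC)cc2c(c1OCOC)C[C@@H]1C[C@@H]3C[C@H](O2)[C@@]1(C)C3(C)C | intermediate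
11 | rac-10 carrying 3-methylbutanoyl on the ring carbon between the two OMOM groups (not isolated) | CC(C)CC(=O)c1c(OCOC)cc2c(c1OCOC)C[C@@H]1C[C@@H]3C[C@H](O2)[C@@]1(C)C3(C)C | intermediate
12 | rac-dihydroxy ketone (11 without the MOM groups) | CC(C)CC(=O)c1c(O)cc2c(c1O)C[C@@H]1C[C@@H]3C[C@H](O2)[C@@]1(C)C3(C)C | intermediate
13 | rac-aryl(dimethyl)iminium chloride (CH=NMe2+ on the ring carbon between OH and ether O of 12; not isolated) | CC(C)CC(=O)c1c(O)c(C=[N+](C)C)c2c(c1O)C[C@@H]1C[C@@H]3C[C@H](O2)[C@@]1(C)C3(C)C.[Cl-] | intermediate
14 | (E)-N-[(1S)-1-phenylethyl]imine of the target, core (1R,2S,4R,6S) | CC(C)CC(=O)c1c(O)c(/C=N/[C@@H](C)c4ccccc4)c2c(c1O)C[C@@H]1C[C@@H]3C[C@H](O2)[C@@]1(C)C3(C)C | intermediate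
15 | target: (1R,2S,4R,6S)-bornane-fused benzoxepine; arene carries CHO ortho to the ether O, then OH, 3-methylbutanoyl, OH round to the CH2-bearing carbon | CC(C)CC(=O)c1c(O)c(C=O)c2c(c1O)C[C@@H]1C[C@@H]3C[C@H](O2)[C@@]1(C)C3(C)C | target

Total step count: 9. Longest linear sequence: 9 steps (1 to 15).

**Steps most likely to fail**

Step 5. The cycloaddition may be too slow at temperatures the diene tolerates, or may revert, because the dienophile is unactivated and the adduct carries a pyramidalised alkene. The fallback sets out from 2 and returns at 10; it lowers the dienophile LUMO with a removable carboxyl group so that ring closure should run at 80–110 °C. Phenol 2 is condensed with 4 (KOH, EtOH) to hydroxybenzylidene ketone F1. Methylenation and isomerisation as in step 4 (one extra equivalent of KOt-Bu for the phenoxide) give phenol diene F2. Conjugate addition to benzyl propiolate (DABCO cat., CH2Cl2) gives benzyl (E)-β-aryloxyacrylate F3, which should cyclise in PhMe to ester adduct F4 (ester exo on C3, trans to the endo oxygen). H2 over Pd/C reduces C5=C6 and cleaves the benzyl ester in one operation to acid F5. Barton reductive decarboxylation (N-hydroxypyridine-2-thione, DCC, DMAP; then t-BuSH, hν) removes the activating group and gives 10.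

Step 4. The double-bond migration may stall at the exocyclic isomers or drift to a benzylidene isomer, and the strong base may degrade the enone before olefination. The fallback sets out from 3 and returns at 8; it places both double bonds by carbonyl chemistry instead of by equilibration. Aldehyde 3 is used in a reductive alkylation of 4,4-dimethylcyclopentane-1,3-dione (Hantzsch ester, L-proline cat., CH2Cl2) to give 2-benzyl-1,3-dione F6. O-methylation at the oxygen remote from the gem-dimethyl group (Me3SiCHN2, MeOH–PhMe) gives vinylogous ester F7. A Stork–Danheiser sequence (MeLi, THF, −78 °C; then cold dilute aqueous oxalic acid) gives enone F8, i-Bu2AlH gives allylic alcohol F9, and MsCl/Et3N elimination towards the ring CH2 gives 8.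

Step 8. The diastereomeric Schiff bases may co-crystallise or equilibrate during chromatography, so that the resolution fails. The fallback sets out from 12 and returns at 15; it resolves through covalent, configurationally stable carbamates before the aldehyde is introduced. Racemic 12 is treated with (S)-1-phenylethyl isocyanate (Et3N, DMAP cat., CH2Cl2), and the bis-carbamates are separated by crystallisation or chromatography to give bis-carbamate F10. K2CO3 in MeOH releases enantiopure dihydroxy ketone F11, and Vilsmeier–Haack formylation with aqueous NaOAc work-up gives 15 directly.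

**Further compounds**

F1 | step 5 | (2E)-2-{[2-hydroxy-4,6-bis(methoxymethoxy)phenyl]methylidene}-5,5-dimethylcyclopentan-1-one | CC1(C)CC/C(=C\c2c(O)cc(OCOC)cc2OCOC)C1=O
F2 | step 5 | 3,5-bis(methoxymethoxy)-2-[(2,3,3-trimethylcyclopenta-1,4-dien-1-yl)methyl]phenol | CC1=C(Cc2c(O)cc(OCOC)cc2OCOC)C=CC1(C)C
F3 | step 5 | benzyl (2E)-3-{3,5-bis(methoxymethoxy)-2-[(2,3,3-trimethylcyclopenta-1,4-dien-1-yl)methyl]phenoxy}prop-2-enoate | O=C(OCc1ccccc1)/C=C/Oc1cc(OCOC)cc(OCOC)c1CC1=C(C)C(C)(C)C=C1
F4 | step 5 | rac-benzyl ester adduct (9 with exo CO2CH2Ph on C3) | c1c(OCOC)cc2c(c1OCOC)CC1=C[C@@H]3[C@@H](C(=O)OCc4ccccc4)[C@H](O2)[C@@]1(C)C3(C)C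
F5 | step 5 | rac-carboxylic acid (10 with exo CO2H on C3) | c1c(OCOC)cc2c(c1OCOC)C[C@@H]1C[C@@H]3[C@@H](C(=O)O)[C@H](O2)[C@@]1(C)C3(C)C
F6 | step 4 | 2-{[2-(ethenyloxy)-4,6-bis(methoxymethoxy)phenyl]methyl}-4,4-dimethylcyclopentane-1,3-dione | CC1(C)CC(=O)C(Cc2c(OC=C)cc(OCOC)cc2OCOC)C1=O
F7 | step 4 | 2-{[2-(ethenyloxy)-4,6-bis(methoxymethoxy)phenyl]methyl}-3-methoxy-5,5-dimethylcyclopent-2-en-1-one | COC1=C(Cc2c(OC=C)cc(OCOC)cc2OCOC)C(=O)C(C)(C)C1
F8 | step 4 | 2-{[2-(ethenyloxy)-4,6-bis(methoxymethoxy)phenyl]methyl}-3,4,4-trimethylcyclopent-2-en-1-one | CC1=C(Cc2c(OC=C)cc(OCOC)cc2OCOC)C(=O)CC1(C)C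
F9 | step 4 | rac-2-{[2-(ethenyloxy)-4,6-bis(methoxymethoxy)phenyl]methyl}-3,4,4-trimethylcyclopent-2-en-1-ol | CC1=C(Cc2c(OC=C)cc(OCOC)cc2OCOC)C(O)CC1(C)C
F10 | step 8 | bis{N-[(1S)-1-phenylethyl]carbamate} of the (1R,2S,4R,6S) enantiomer of 12 | CC(C)CC(=O)c1c(OC(=O)N[C@@H](C)c4ccccc4)cc2c(c1OC(=O)N[C@@H](C)c5ccccc5)C[C@@H]1C[C@@H]3C[C@H](O2)[C@@]1(C)C3(C)C
F11 | step 8 | (1R,2S,4R,6S) enantiomer of dihydroxy ketone 12 | CC(C)CC(=O)c1c(O)cc2c(c1O)C[C@@H]1C[C@@H]3C[C@H](O2)[C@@]1(C)C3(C)C
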